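The butenolide is dismantled at its carbonyl carbon. Numbering: lactone O1–C2(=O)–C3=C4–C5, polyene carbons c1–c9 outward from the alkyne. C2 is the one ring atom that does not belong to a linear enone C3=C4–C5(=O)–c9. It merely bridges vinylic C3, the carbon holding the ring B vinyl arm, to O1, the C5 ketone oxygen in enol form. It is therefore brought in as carbon monoxide: a single palladium-catalysed operation makes C3–C2 and C2–O1, closes the lactone and sets up the (Z)-C5=c9 alkene. The precursor is the (Z)-iodo dienone 22: iodine on C3 cis to the C5 carbonyl, a doubly activated c9 methylene, the finished ring B arm, and a c6 silyl ether.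

Key step: step 16

Remark: the carbinol carbon formed in step 13 is carried as a mixture of epimers, because step 14 turns it into the C5 ketone.

Step 1
Reactants: 1 ketoisophorone (2,6,6-trimethylcyclohex-2-ene-1,4-dione)
Product: 2 (6R)-levodione, (R)-2,2,6-trimethylcyclohexane-1,4-dione
Conditions: ene-reductase OYE2, NADP+ (cat.), glucose dehydrogenase, D-glucose, phosphate buffer pH 7, 30 °C
Reagents that add atoms: none
Why: Biocatalytic conjugate reduction by a flavin-dependent ene-reductase, in which trans addition of hydride and proton inside the active site fixes the new methyl-bearing centre C6 as R under enzyme control and leaves both carbonyl groups intact.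

Step 2
Reactants: 2 (6R)-levodione
Product: 3 (4R,6R)-actinol, (4R,6R)-4-hydroxy-2,2,6-trimethylcyclohexanone
Conditions: H2, Raney Ni, MeOH, rt; recrystallisation
Reagents that add atoms: none
Why: Heterogeneous catalytic hydrogenation reduces only the unhindered C4 ketone (C1 is flanked by a quaternary and a tertiary carbon), and hydrogen arrives from the face away from the axial C2 methyl, so C4 is set as R with the hydroxyl trans to the C6 methyl; recrystallisation removes the minor cis alcohol.

Step 3
Reactants: 3 (4R,6R)-actinol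
Product: 4 (4R,6R)-4-(tert-butyldimethylsilyloxy)-2,2,6-trimethylcyclohexanone
Conditions: TBSCl, imidazole, DMF, rt
Reagents that add atoms: tert-butyldimethylsilyl chloride, CC(C)(C)[Si](C)(C)Cl
Why: Imidazole-promoted silylation of the only hydroxyl group, which touches no stereocentre.

Step 4
Reactants: 4 silylated actinol
Product: 6 (R)-4-(tert-butyldimethylsilyloxy)-2,6,6-trimethylcyclohex-1-enyl triflate, via lithium enolate 5 (not isolated)
Conditions: LiN(iPr)2, THF, −78 to 0 °C; PhNTf2, −78 °C to rt; aq NH4Cl
Reagents that add atoms: N-phenylbis(trifluoromethanesulfonimide), O=S(=O)(N(c1ccccc1)S(=O)(=O)C(F)(F)F)C(F)(F)F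
Why: Enolate O-triflation, in which deprotonation can occur only at C6 because C2 is quaternary, so a single tetrasubstituted enol triflate forms; C6 is erased and the silyloxy-bearing centre (R) is untouched.

Step 5
Reactants: 6 enol triflate
Product: 7 methyl (R)-4-(tert-butyldimethylsilyloxy)-2,6,6-trimethylcyclohex-1-ene-1-carboxylate
Conditions: Pd(OAc)2 (5 mol %), PPh3 (10 mol %), CO (1 atm), MeOH, NEt3, DMF, 40 °C
Reagents that add atoms: carbon monoxide, [C-]#[O+]; methanol, CO
Why: Palladium-catalysed alkoxycarbonylation of an enol triflate (oxidative addition, CO insertion, methanolysis of the acylpalladium) places the one-carbon handle on the ring without moving the alkene.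

Step 6
Reactants: 7 methyl ester
Product: 8 [(R)-4-(tert-butyldimethylsilyloxy)-2,6,6-trimethylcyclohex-1-enyl]methanol
Conditions: i-Bu2AlH (2.5 equiv), CH2Cl2, −78 °C; aqueous work-up
Reagents that add atoms: none
Why: 1,2-Reduction of a conjugated ester by i-Bu2AlH gives the allylic alcohol and leaves the tetrasubstituted alkene and the silyl ether alone.

Step 7
Reactants: 8 allylic alcohol
Product: 9 [(1R,4S,6R)-4-(tert-butyldimethylsilyloxy)-2,2,6-trimethyl-7-oxabicyclo[4.1.0]heptan-1-yl]methanol
Conditions: Ti(OiPr)4 (0.2 equiv), D-(−)-diethyl tartrate (0.25 equiv), t-BuOOH, 4 Å sieves, CH2Cl2, −20 °C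
Reagents that add atoms: tert-butyl hydroperoxide, CC(C)(C)OO
Why: Sharpless asymmetric epoxidation, in which the titanium–D-(−)-tartrate complex binds the allylic alcohol and the peroxide and transfers oxygen to the face that gives the 2R series of epoxy alcohols, here the face anti to the C4 silyloxy group, so C1 (R) and C6 (R) are set together by reagent control in one syn addition.

Step 8
Reactants: 9 epoxy alcohol
Product: 10 (1S,4S,6R)-4-(tert-butyldimethylsilyloxy)-2,2,6-trimethyl-7-oxabicyclo[4.1.0]heptane-1-carbaldehyde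
Conditions: Pr4NRuO4 (5 mol %), N-methylmorpholine N-oxide, 4 Å sieves, CH2Cl2, rt
Reagents that add atoms: none
Why: Ley–Griffith oxidation under neutral conditions stops at the aldehyde, and quaternary C1 cannot epimerise (its descriptor changes only through the priority rules).

Step 9
Reactants: 10 epoxy aldehyde; 11 (3-trimethylsilylprop-2-ynyl)triphenylphosphonium bromide
Product: 13 (1S,4S,6R)-4-(tert-butyldimethylsilyloxy)-2,2,6-trimethyl-1-[(E)-4-(trimethylsilyl)but-1-en-3-ynyl]-7-oxabicyclo[4.1.0]heptane, via propargylic ylide 12 (not isolated)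
Conditions: 11, n-BuLi, THF, −78 to 0 °C; then 10, −78 °C to rt
Reagents that add atoms: none
Why: Wittig olefination, in which the semi-stabilised propargylic ylide and the hindered, non-enolisable α-quaternary aldehyde should favour the E enyne; any Z isomer is removed by chromatography and the ring stereocentres are not involved.

Step 10
Reactants: 13 C-silylated enyne
Product: 14 (1S,4S,6R)-1-[(E)-but-1-en-3-ynyl]-4-(tert-butyldimethylsilyloxy)-2,2,6-trimethyl-7-oxabicyclo[4.1.0]heptane
Conditions: K2CO3 (0.2 equiv), MeOH, rt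
Reagents that add atoms: none
Why: Base-catalysed methanolysis cleaves only the alkynyl C–Si bond, because an acetylide leaves silicon readily, while the silyl ether and the epoxide are inert to K2CO3.

Step 11
Reactants: 15 (E)-3-methylpent-2-en-4-yn-1-ol
Product: 16 (E)-tert-butyldimethyl(3-methylpent-2-en-4-ynyloxy)silane
Conditions: TBSCl, imidazole, DMF, rt
Reagents that add atoms: tert-butyldimethylsilyl chloride, CC(C)(C)[Si](C)(C)Cl
Why: Imidazole-promoted silylation of the primary alcohol, giving an allylic oxygen substituent that zerovalent palladium will not ionise later.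

Step 12
Reactants: 16 silylated enynol
Product: 18 (E)-5-(tert-butyldimethylsilyloxy)-3-methylpent-3-enal, via dienyl dicyclohexylborane 17 (not isolated)
Conditions: Cy2BH (from BH3·SMe2 and cyclohexene), THF, 0 °C; then 30% H2O2, pH 7 phosphate buffer, 0 °C; used at once
Reagents that add atoms: hydrogen peroxide, OO
Why: Hydroboration–oxidation, in which the bulky dialkylborane adds syn and anti-Markovnikov to the terminal alkyne only (the trisubstituted alkene is too hindered), and buffered oxidation gives the dienol, which tautomerises kinetically to the β,γ-unsaturated aldehyde with the E alkene intact.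

Step 13
Reactants: 14 ring B enyne; 18 aldehyde
Product: 20 propargylic alcohol TBSO–c6H2–c7H=c8(CH3)–c9H2–C5H(OH)–C4≡C3–CH=CH–ring B (C5 epimers), via lithium acetylide 19 (not isolated)
Conditions: 14, n-BuLi, THF, −78 °C; then 18, −78 °C; aq NH4Cl
Reagents that add atoms: none
Why: 1,2-Addition of a lithium acetylide to an aldehyde, which at −78 °C outruns enolisation of the c9 methylene; the new C5 carbinol centre is of no consequence because the next step oxidises it.

Step 14
Reactants: 20 propargylic alcohol
Product: 21 ynone TBSO–c6H2–c7H=c8(CH3)–c9H2–C5(=O)–C4≡C3–CH=CH–ring B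
Conditions: activated MnO2, CH2Cl2, rt
Reagents that add atoms: none
Why: MnO2 oxidation of an activated propargylic alcohol on a neutral surface gives the ynone without acid or base that could move the c7=c8 alkene into conjugation.

Step 15
Reactants: 21 ynone
Product: 22 (Z)-iodo dienone TBSO–c6H2–c7H=c8(CH3)–c9H2–C5(=O)–C4H=C3(I)–CH=CH–ring B, iodine cis to the C5 carbonyl
Conditions: NaI (1.5 equiv), AcOH (3 equiv), MeCN, 0 °C to rt, dark
Reagents that add atoms: sodium iodide, [Na+].[I-]
Why: Conjugate hydroiodination of an ynone, in which iodide adds to the β-carbon C3 and the iodoallenol is protonated at C4 on the side away from iodine; this net anti addition gives the kinetic Z isomer, and the few equivalents of weak acid spare the epoxide and both silyl ethers.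

Step 16
Reactants: 22 (Z)-iodo dienone
Product: 23 ring B (Z)-ylidenebutenolide with the c6 silyl ether
Conditions: CO (1 atm), PdCl2(PPh3)2 (5 mol %), NEt3 (2 equiv), dry DMF, 25–40 °C, dark
Reagents that add atoms: carbon monoxide, [C-]#[O+]
Why: Zerovalent palladium, formed in situ from PdCl2(PPh3)2, inserts into the C3–I bond with retention and CO then inserts, so the acylpalladium carbon C2 is held cis to the C5 carbonyl across C3=C4. The in-plane lone pair of the C5 oxygen attacks C2 in a 5-exo-trig acyl substitution while NEt3 removes a c9 proton, acidified by both the ketone and the c7=c8 alkene; this forms C2–O1, closes the lactone, frees zerovalent palladium and leaves the C5=c9 double bond. The closest known reaction type is the carbonylative lactonisation of (Z)-β-iodoenones to 5-alkylidenebutenolides. No stereocentre is created, and the C5=c9 alkene should be Z because the E arrangement presses c8 against C4–H (allylic strain) and Z is also the thermodynamic isomer. O- over C-acylation cannot come from ring size, since attack by c9 would also close a five-membered ring (a cyclopentenedione); it comes from stereoelectronics, because c9 attack is a disfavoured 5-(enolendo)-exo-trig closure whose π lobe cannot reach C2 in the planar Z-enone, whereas the oxygen lone pair points straight at it. Chemoselectivity rests on oxidative addition to the vinyl iodide being far faster than ionisation of the hindered tetrasubstituted vinyl epoxide, and on silyloxide being too poor a leaving group for allylpalladium formation or vinylogous elimination, which is why c6 carries a silyl ether and not an ester.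

Step 17
Reactants: 6 enol triflate; 15 (E)-3-methylpent-2-en-4-yn-1-ol
Product: 24 (E)-5-[(R)-4-(tert-butyldimethylsilyloxy)-2,6,6-trimethylcyclohex-1-enyl]-3-methylpent-2-en-4-yn-1-ol
Conditions: Pd(PPh3)4 (5 mol %), CuI (10 mol %), i-Pr2NH, DMF, rt to 50 °C
Reagents that add atoms: none
Why: Sonogashira coupling (oxidative addition to the enol triflate, transmetalation from the copper acetylide, reductive elimination) joins ring A to the alkyne, keeps the E c1=c2 alkene of 15 and tolerates the free primary alcohol.

Step 18
Reactants: 24 ring A enynol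
Product: 25 (E)-5-[(R)-4-(tert-butyldimethylsilyloxy)-2,6,6-trimethylcyclohex-1-enyl]-3-methylpent-2-en-4-ynal
Conditions: activated MnO2, CH2Cl2, rt
Reagents that add atoms: none
Why: MnO2 oxidation is selective for the allylic alcohol and stops at the enal c3 aldehyde.

Step 19
Reactants: 25 ring A enynal; 26 ethyl (triphenylphosphoranylidene)acetate
Product: 27 ethyl (2E,4E)-7-[(R)-4-(tert-butyldimethylsilyloxy)-2,6,6-trimethylcyclohex-1-enyl]-5-methylhepta-2,4-dien-6-ynoate
Conditions: CH2Cl2, rt
Reagents that add atoms: none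
Why: Wittig olefination with a stabilised ester ylide needs no added base and gives the E c3=c4 alkene.

Step 20
Reactants: 27 dienynoate
Product: 28 (2E,4E)-7-[(R)-4-(tert-butyldimethylsilyloxy)-2,6,6-trimethylcyclohex-1-enyl]-5-methylhepta-2,4-dien-6-yn-1-ol
Conditions: i-Bu2AlH (2.5 equiv), CH2Cl2, −78 °C; aqueous work-up
Reagents that add atoms: none
Why: 1,2-Reduction of the conjugated ester by i-Bu2AlH gives the c5 allylic alcohol without touching the alkyne, the alkenes or the silyl ether.

Step 21
Reactants: 28 dienynol
Product: 29 (2E,4E)-dienynyl bromide (c5 bromide of 28)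
Conditions: CBr4, PPh3, CH2Cl2, −20 °C; used crude
Reagents that add atoms: carbon tetrabromide, BrC(Br)(Br)Br
Why: Appel bromination, an SN2 displacement of the oxyphosphonium ion by bromide under neutral, cold conditions, keeps the diene geometry.

Step 22
Reactants: 29 dienynyl bromide
Product: 30 diethyl [(2E,4E)-7-[(R)-4-(tert-butyldimethylsilyloxy)-2,6,6-trimethylcyclohex-1-enyl]-5-methylhepta-2,4-dien-6-ynyl]phosphonate
Conditions: P(OEt)3 (neat), 90 °C
Reagents that add atoms: triethyl phosphite, CCOP(OCC)OCC
Why: Michaelis–Arbuzov reaction, in which phosphorus displaces the primary allylic bromide and bromide then dealkylates the phosphonium ion to the phosphonate.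

Step 23
Reactants: 23 ylidenebutenolide
Product: 31 c6 allylic alcohol of the ylidenebutenolide (ring B silyl ether retained)
Conditions: HF·pyridine, excess pyridine, THF, 0 °C
Reagents that add atoms: none
Why: Fluoride-mediated desilylation under steric control, in which buffered HF·pyridine cleaves the unhindered primary allylic silyl ether much faster than the secondary ring B ether, and the pyridine buffer protects the epoxide from acid.

Step 24
Reactants: 31 allylic alcohol
Product: 32 c6 aldehyde of the ylidenebutenolide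
Conditions: activated MnO2, CH2Cl2, rt, dark
Reagents that add atoms: none
Why: MnO2 oxidation of the primary allylic alcohol gives the conjugated aldehyde under neutral conditions that leave the lactone, the epoxide and all alkene geometries alone.

Step 25
Reactants: 30 ring A phosphonate; 32 butenolide aldehyde
Product: 34 bis(tert-butyldimethylsilyl) ether of the target, via lithiated phosphonate 33 (not isolated)
Conditions: 30, n-BuLi, THF–DMPU, −78 °C; then 32, −78 to −20 °C, dark; aq NH4Cl
Reagents that add atoms: none
Why: Horner–Wadsworth–Emmons olefination of an allylic phosphonate carbanion with an enal, in which reversible addition and elimination through the less crowded trans-oxaphosphetane should give the E c5=c6 alkene, and the soft delocalised anion attacks the aldehyde in preference to the lactone at low temperature.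

Step 26
Reactants: 34 bis-silyl ether
Product: 35 target CNP0180336.1
Conditions: Bu4NF, AcOH (1:1), THF, rt, dark, argon
Reagents that add atoms: none
Why: Fluoride-mediated cleavage of both secondary silyl ethers, with acetic acid tempering the basicity of Bu4NF so that the lactone, the epoxide and the polyene geometry persist; no stereocentre is affected.

Compound list
1 | ketoisophorone (2,6,6-trimethylcyclohex-2-ene-1,4-dione) | CC1=CC(=O)CC(C)(C)C1=O | starting material
2 | (6R)-levodione | C[C@@H]1CC(=O)CC(C)(C)C1=O | intermediate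
3 | (4R,6R)-actinol | C[C@@H]1C[C@@H](O)CC(C)(C)C1=O | intermediate
4 | (4R,6R)-4-(tert-butyldimethylsilyloxy)-2,2,6-trimethylcyclohexanone | C[C@@H]1C[C@@H](O[Si](C)(C)C(C)(C)C)CC(C)(C)C1=O | intermediate
5 | lithium enolate of 4 (not isolated) | CC1=C([O-])C(C)(C)C[C@H](O[Si](C)(C)C(C)(C)C)C1.[Li+] | intermediate
6 | (R)-4-(tert-butyldimethylsilyloxy)-2,6,6-trimethylcyclohex-1-enyl triflate | CC1=C(OS(=O)(=O)C(F)(F)F)C(C)(C)C[C@H](O[Si](C)(C)C(C)(C)C)C1 | intermediate
7 | methyl (R)-4-(tert-butyldimethylsilyloxy)-2,6,6-trimethylcyclohex-1-ene-1-carboxylate | CC1=C(C(=O)OC)C(C)(C)C[C@H](O[Si](C)(C)C(C)(C)C)C1 | intermediate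
8 | [(R)-4-(tert-butyldimethylsilyloxy)-2,6,6-trimethylcyclohex-1-enyl]methanol | CC1=C(CO)C(C)(C)C[C@H](O[Si](C)(C)C(C)(C)C)C1 | intermediate
9 | [(1R,4S,6R)-4-(tert-butyldimethylsilyloxy)-2,2,6-trimethyl-7-oxabicyclo[4.1.0]heptan-1-yl]methanol | OC[C@@]12O[C@]1(C)C[C@@H](O[Si](C)(C)C(C)(C)C)CC2(C)C | intermediate
10 | (1S,4S,6R)-4-(tert-butyldimethylsilyloxy)-2,2,6-trimethyl-7-oxabicyclo[4.1.0]heptane-1-carbaldehyde | O=C[C@@]12O[C@]1(C)C[C@@H](O[Si](C)(C)C(C)(C)C)CC2(C)C | intermediate
11 | (3-trimethylsilylprop-2-ynyl)triphenylphosphonium bromide | C[Si](C)(C)C#CC[P+](c1ccccc1)(c1ccccc1)c1ccccc1.[Br-] | starting material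
12 | (3-trimethylsilylprop-2-ynylidene)triphenylphosphorane (not isolated) | C[Si](C)(C)C#CC=P(c1ccccc1)(c1ccccc1)c1ccccc1 | intermediate
13 | ring B (E)-enyne, C-trimethylsilylated | C[Si](C)(C)C#C/C=C/[C@@]12O[C@]1(C)C[C@@H](O[Si](C)(C)C(C)(C)C)CC2(C)C | intermediate
14 | ring B (E)-enyne, terminal alkyne | C#C/C=C/[C@@]12O[C@]1(C)C[C@@H](O[Si](C)(C)C(C)(C)C)CC2(C)C | intermediate
15 | (E)-3-methylpent-2-en-4-yn-1-ol | C#C/C(C)=C/CO | starting material
16 | (E)-tert-butyldimethyl(3-methylpent-2-en-4-ynyloxy)silane | C#C/C(C)=C/CO[Si](C)(C)C(C)(C)C | intermediate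
17 | (1E,3E)-5-(tert-butyldimethylsilyloxy)-3-methylpenta-1,3-dienyl(dicyclohexyl)borane (not isolated) | CC(/C=C/B(C1CCCCC1)C1CCCCC1)=C\CO[Si](C)(C)C(C)(C)C | intermediate
18 | (E)-5-(tert-butyldimethylsilyloxy)-3-methylpent-3-enal | O=CC/C(C)=C/CO[Si](C)(C)C(C)(C)C | intermediate
19 | lithium acetylide of 14 (not isolated) | [Li+].[C-]#C/C=C/[C@@]12O[C@]1(C)C[C@@H](O[Si](C)(C)C(C)(C)C)CC2(C)C | intermediate
20 | C5 propargylic alcohol (epimers at C5) | CC(C)(C)[Si](C)(C)OC/C=C(C)/CC(O)C#C/C=C/[C@@]12O[C@]1(C)C[C@@H](O[Si](C)(C)C(C)(C)C)CC2(C)C | intermediate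
21 | C5 ynone | CC(C)(C)[Si](C)(C)OC/C=C(C)/CC(=O)C#C/C=C/[C@@]12O[C@]1(C)C[C@@H](O[Si](C)(C)C(C)(C)C)CC2(C)C | intermediate
22 | (Z)-C3-iodo dienone with ring B arm and c6 silyl ether | CC(C)(C)[Si](C)(C)OC/C=C(C)/CC(=O)/C=C(\I)/C=C/[C@@]12O[C@]1(C)C[C@@H](O[Si](C)(C)C(C)(C)C)CC2(C)C | intermediate
23 | ring B (Z)-ylidenebutenolide with c6 silyl ether | CC(C)(C)[Si](C)(C)OC/C=C(C)/C=C1C=C(/C=C/[C@@]23O[C@]2(C)C[C@@H](O[Si](C)(C)C(C)(C)C)CC3(C)C)C(=O)O/1 | intermediate
24 | ring A enynol (c3 alcohol) | CC1=C(C#C/C(C)=C/CO)C(C)(C)C[C@H](O[Si](C)(C)C(C)(C)C)C1 | intermediate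
25 | ring A enynal (c3 aldehyde) | CC1=C(C#C/C(C)=C/C=O)C(C)(C)C[C@H](O[Si](C)(C)C(C)(C)C)C1 | intermediate
26 | ethyl (triphenylphosphoranylidene)acetate | CCOC(=O)C=P(c1ccccc1)(c1ccccc1)c1ccccc1 | starting material
27 | ring A (2E,4E)-dienynoate | CC1=C(C#C/C(C)=C/C=C/C(=O)OCC)C(C)(C)C[C@H](O[Si](C)(C)C(C)(C)C)C1 | intermediate
28 | ring A (2E,4E)-dienynol (c5 alcohol) | CC1=C(C#C/C(C)=C/C=C/CO)C(C)(C)C[C@H](O[Si](C)(C)C(C)(C)C)C1 | intermediate
29 | ring A (2E,4E)-dienynyl bromide | CC1=C(C#C/C(C)=C/C=C/CBr)C(C)(C)C[C@H](O[Si](C)(C)C(C)(C)C)C1 | intermediate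
30 | ring A (2E,4E)-dienynyl diethyl phosphonate | CC1=C(C#C/C(C)=C/C=C/CP(=O)(OCC)OCC)C(C)(C)C[C@H](O[Si](C)(C)C(C)(C)C)C1 | intermediate
31 | ylidenebutenolide c6 allylic alcohol | OC/C=C(C)/C=C1C=C(/C=C/[C@@]23O[C@]2(C)C[C@@H](O[Si](C)(C)C(C)(C)C)CC3(C)C)C(=O)O/1 | intermediate
32 | ylidenebutenolide c6 aldehyde | O=C/C=C(C)/C=C1C=C(/C=C/[C@@]23O[C@]2(C)C[C@@H](O[Si](C)(C)C(C)(C)C)CC3(C)C)C(=O)O/1 | intermediate
33 | lithiated phosphonate from 30 (not isolated) | CC1=C(C#C/C(C)=C/C=C/[CH-]P(=O)(OCC)OCC)C(C)(C)C[C@H](O[Si](C)(C)C(C)(C)C)C1.[Li+] | intermediate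
34 | bis(tert-butyldimethylsilyl) ether of the target | CC1=C(C#C/C(C)=C/C=C/C=C/C=C(C)/C=C2C=C(/C=C/[C@@]34O[C@]3(C)C[C@@H](O[Si](C)(C)C(C)(C)C)CC4(C)C)C(=O)O/2)C(C)(C)C[C@H](O[Si](C)(C)C(C)(C)C)C1 | intermediate
35 | CNP0180336.1 (ring A carbinol R; ring B 3S,5R,6S in carotenoid numbering) | CC1=C(C#C/C(C)=C/C=C/C=C/C=C(C)/C=C2C=C(/C=C/[C@@]34O[C@]3(C)C[C@@H](O)CC4(C)C)C(=O)O/2)C(C)(C)C[C@H](O)C1 | target

Total step count: 26. Longest linear sequence: 18 steps (steps 1–10, 13–16 and 23–26).

Steps most likely to fail

Step 16.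
- **What may go wrong:** capture of the acylpalladium by the C5 oxygen may be slower than its diversion by adventitious water or by reduction. Zerovalent palladium may start to ionise the vinyl epoxide. The ylidene geometry may erode.
- **Fallback:** this route gives up CO, sets out from 16 and 10, and comes back at 23. Alkyne 16 is coupled with commercial (E)-2,3-dibromoacrylic acid at its more reactive β-bromide (Pd(PPh3)4, CuI, NEt3, MeCN). The carboxylate adds 5-exo-dig to the new enyne in the same pot and gives the (Z)-3-bromo-5-ylidenebutenolide F1. Aldehyde 10 is converted by a Takai-type stannyl olefination (CrCl2, Bu3SnCHBr2, LiI, THF–DMF) into the ring B (E)-vinylstannane F2. Stille coupling of F1 with F2 (Pd2(dba)3, AsPh3, NMP, rt) places the arm on C3 and delivers 23.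

Step 15.
- **What may go wrong:** acid-promoted equilibration may erode the Z geometry. Iodide may add 1,6 through the enyne. The c7=c8 alkene may migrate into conjugation. Iodide and acid may open the epoxide.
- **Fallback:** this route avoids both the ynone and the acid, sets out from 20, and comes back at 22. Hydroxyl-directed trans-hydroalumination of 20 with NaAlH2(OCH2CH2OMe)2 (THF, 0 °C) places aluminium on C3 within a cyclic alkoxyaluminate, hence cis to the carbinol carbon. Iodine at −78 °C replaces it with retention to give the (Z)-iodo allylic alcohol F3. MnO2 oxidation of F3 then gives 22.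

Step 25.
- **What may go wrong:** E selectivity at c5=c6 may be incomplete. The delocalised carbanion may attack through its γ-position. The base may degrade the ylidenebutenolide aldehyde.
- **Fallback:** this route replaces carbonyl olefination by a stereoretentive cross-coupling at c4–c5, sets out from 32 and 25, and comes back at 34. Takai iodoolefination of 32 (CrCl2, CHI3, THF, 0 °C) gives the (E)-dienyl iodide F4. Stannyl olefination of 25 (CrCl2, Bu3SnCHBr2, LiI) gives the ring A (E)-dienynylstannane F5. Stille coupling of F4 with F5 (Pd2(dba)3, AsPh3, NMP, rt, dark) gives 34.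

Further compounds
F1 | step 16 | (Z)-3-bromo-5-ylidenebutenolide with c6 silyl ether | CC(C)(C)[Si](C)(C)OC/C=C(C)/C=C1C=C(Br)C(=O)O/1
F2 | step 16 | ring B (E)-vinyl tributylstannane | CCCC[Sn](CCCC)(CCCC)/C=C/[C@@]12O[C@]1(C)C[C@@H](O[Si](C)(C)C(C)(C)C)CC2(C)C
F3 | step 15 | (Z)-C3-iodo allylic alcohol (C5 epimers) | CC(C)(C)[Si](C)(C)OC/C=C(C)/CC(O)/C=C(\I)/C=C/[C@@]12O[C@]1(C)C[C@@H](O[Si](C)(C)C(C)(C)C)CC2(C)C
F4 | step 25 | ylidenebutenolide (E)-c5 dienyl iodide | I/C=C/C=C(C)/C=C1C=C(/C=C/[C@@]23O[C@]2(C)C[C@@H](O[Si](C)(C)C(C)(C)C)CC3(C)C)C(=O)O/1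
F5 | step 25 | ring A (E)-c4 dienynyl tributylstannane | CC1=C(C#C/C(C)=C/C=C/[Sn](CCCC)(CCCC)CCCC)C(C)(C)C[C@H](O[Si](C)(C)C(C)(C)C)C1
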